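The dienone ring (C-1' bearing the lactam, C-2' enol, C-3' H, C-4' methyl, C-5' gem-diprenyl, C-6' carbonyl) is a cyclic 1,3-diketone: C-1'/C-6' form an acetate unit and C-2' to C-5' a masked vinylketene. The key step therefore expands 3-methyl-4,4-diprenylcyclobutenone with the dianion of an enantiopure (isoindolinonyl)acetate: 1,2-addition makes C-1'–C-2', oxyanion-accelerated 4π ring opening releases a dienolate whose fully substituted γ-terminus acylates the ester, making C-5'–C-6' and the quaternary centre. The stereocentre comes from a sulfinimine Mannich addition, the cyclobutenone from a keteniminium–propyne [2+2] cycloaddition.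

Key step: step 8

Remark: the target is one enol tautomer of a 2-substituted cyclohexene-1,3-dione; the route is aimed at this interconverting tautomeric system, with the lactam stereocentre R as drawn.

Step 1
Reactants: 1 2-bromo-6-methoxybenzaldehyde; 2 (R)-2-methylpropane-2-sulfinamide
Product: 3 (R,E)-N-[(2-bromo-6-methoxyphenyl)methylidene]-2-methylpropane-2-sulfinamide
Conditions: Ti(OEt)4 (2 equiv), THF, 50 °C
Reagents that add atoms: none
Why: Lewis acid-mediated condensation of an aldehyde with a sulfinamide, Ti(OEt)4 taking up the water; the sulfur stereocentre is carried over unchanged and the aldimine should form as the E isomer.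

Step 2
Reactants: 3 (R,E)-N-[(2-bromo-6-methoxyphenyl)methylidene]-2-methylpropane-2-sulfinamide; 4 methyl acetate
Product: 7 methyl (3S)-3-(2-bromo-6-methoxyphenyl)-3-{[(R)-tert-butylsulfinyl]amino}propanoate, via lithium enolate of methyl acetate 5 (not isolated), via triisopropoxytitanium enolate of methyl acetate 6 (not isolated)
Conditions: 4 (2 equiv), LiN(iPr)2 (2 equiv), THF, −78 °C; ClTi(OiPr)3 (4 equiv); then 3, −78 °C; aq. NH4Cl
Reagents that add atoms: none
Why: Mannich-type addition of a titanium ester enolate to an N-sulfinyl aldimine through a chelated chair (Zimmerman–Traxler-type) transition state with the tert-butyl group pseudo-equatorial, so the (R)-sulfur should direct the enolate to the Si face and set C-3 as S.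

Step 3
Reactants: 7 methyl (3S)-3-(2-bromo-6-methoxyphenyl)-3-{[(R)-tert-butylsulfinyl]amino}propanoate
Product: 8 methyl (3S)-3-amino-3-(2-bromo-6-methoxyphenyl)propanoate hydrochloride
Conditions: HCl (4 M in dioxane), MeOH, 0 °C to rt
Reagents that add atoms: hydrogen chloride, Cl
Why: acidic methanolysis of the N–S bond of a sulfinamide, which transfers the sulfinyl group to methanol and leaves the ester, the aryl bromide and the carbon stereocentre untouched.

Step 4
Reactants: 8 methyl (3S)-3-amino-3-(2-bromo-6-methoxyphenyl)propanoate hydrochloride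
Product: 9 methyl 2-[(1S)-7-methoxy-3-oxo-2,3-dihydro-1H-isoindol-1-yl]acetate
Conditions: Pd(OAc)2 (5 mol %), Xantphos (6 mol %), CO (1 atm), Et3N (3 equiv), toluene, 90 °C
Reagents that add atoms: carbon monoxide, [C-]#[O+]
Why: palladium-catalysed aminocarbonylation of an ortho-bromobenzylamine (oxidative addition, CO insertion, capture of the acyl-palladium by the primary amine) should close the five-membered lactam without touching the benzylic stereocentre.

Step 5
Reactants: 10 N,N-dimethylacetamide; 11 1-bromo-3-methylbut-2-ene (prenyl bromide)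
Product: 13 N,N,5-trimethylhex-4-enamide, via lithium enolate of N,N-dimethylacetamide 12 (not isolated)
Conditions: LiN(iPr)2 (1.05 equiv), THF, −78 °C; 11 (1.0 equiv), −78 to 0 °C
Reagents that add atoms: none
Why: SN2 alkylation of a tertiary amide enolate with a primary allylic bromide, held at one equivalent of base and electrophile so that monoalkylation dominates; any doubly alkylated material is the product of step 6 and can be carried forward.

Step 6
Reactants: 13 N,N,5-trimethylhex-4-enamide; 11 1-bromo-3-methylbut-2-ene (prenyl bromide)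
Product: 15 N,N,5-trimethyl-2-(3-methylbut-2-en-1-yl)hex-4-enamide, via lithium enolate of N,N,5-trimethylhex-4-enamide 14 (not isolated)
Conditions: LiN(iPr)2 (1.1 equiv), THF, −78 °C; 11 (1.2 equiv), −78 °C to rt
Reagents that add atoms: none
Why: second SN2 alkylation of an amide enolate with the same allylic bromide; the enolate should form cleanly because the tertiary amide has no competing acidic site, and a third alkylation is blocked by steric hindrance at the tertiary α-carbon.

Step 7
Reactants: 15 N,N,5-trimethyl-2-(3-methylbut-2-en-1-yl)hex-4-enamide; 16 propyne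
Product: 19 3-methyl-4,4-bis(3-methylbut-2-en-1-yl)cyclobut-2-en-1-one, via keteniminium triflate 17 (not isolated), via cyclobuteniminium triflate 18 (not isolated)
Conditions: Tf2O (1.2 equiv), 2,4,6-collidine (1.2 equiv), 16 (excess), ClCH2CH2Cl, −20 to 40 °C, sealed vessel; then H2O
Reagents that add atoms: water, O
Why: keteniminium–alkyne [2+2] cycloaddition in which the electrophilic iminium carbon bonds to the terminal alkyne carbon (the more substituted vinyl cation closes onto the diprenyl carbon), so the methyl group ends at C-3, and hydrolysis of the cyclobuteniminium salt gives the enone.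

Step 8
Reactants: 9 methyl 2-[(1S)-7-methoxy-3-oxo-2,3-dihydro-1H-isoindol-1-yl]acetate; 19 3-methyl-4,4-bis(3-methylbut-2-en-1-yl)cyclobut-2-en-1-one
Product: 23 (3R)-3-[2-hydroxy-4-methyl-5,5-bis(3-methylbut-2-en-1-yl)-6-oxocyclohexa-1,3-dien-1-yl]-4-methoxy-2,3-dihydro-1H-isoindol-1-one, via dilithio enolate of the lactam ester 20 (not isolated), via dilithium cyclobutenoxide adduct 21 (not isolated), via dilithium dienolate 22 (not isolated)
Conditions: 9, LiN(iPr)2 (2.1 equiv), THF, −78 °C; 19 (1.1 equiv), −78 to 0 °C; then AcOH (3 equiv), 0 °C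
Reagents that add atoms: none
Why: Proposed new method: the enolate carbon of dianion 20 adds to the strained carbonyl of 19 (C-1'–C-2'), cyclobutenoxide 21 undergoes oxyanion-accelerated conrotatory 4π ring opening to dienolate 22, and the γ-carbon of 22 attacks the methyl ester (C-5'–C-6') with loss of methoxide, which then deprotonates the product to the stable diketonate. The closest known reaction types are the benzannulation of lithium ynolates with vinylketenes (C-acylation, then ring closure onto the diene terminus), the alkoxide-accelerated ring opening of cyclobutenols formed by carbanion addition to cyclobutenones, and the Dieckmann condensation. The six-membered ring closes by a 6-(enolendo)-exo-trig acyl substitution, set up because torquoselective outward rotation of the oxido group turns the ester-bearing carbon inward, cis to the diene terminus. No new stereocentre is formed (C-5' carries two identical prenyl groups and C-1' becomes sp2), and the lactam stereocentre should survive because the nitrogen stays lithiated, as in the known doubly lithiated N-acyl β-amino esters, so that β-elimination would have to expel an amide dianion. The step needs 1,2-addition to win over γ-deprotonation of the cyclobutenone methyl group, and γ-acylation to win over internal proton transfer from C-1'–H. The first is favoured by the low temperature and the strain-activated carbonyl; the second by the absence of any proton source more acidic than diisopropylamine and by the fact that α-attack would give a four-membered ring.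

Compound list
1 | 2-bromo-6-methoxybenzaldehyde | COc1cccc(Br)c1C=O | starting material
2 | (R)-2-methylpropane-2-sulfinamide | CC(C)(C)[S@@](=O)N | starting material
3 | (R,E)-N-[(2-bromo-6-methoxyphenyl)methylidene]-2-methylpropane-2-sulfinamide | CC(C)(C)[S@@](=O)/N=C/c1c(Br)cccc1OC | intermediate
4 | methyl acetate | COC(C)=O | starting material
5 | lithium enolate of methyl acetate | COC(=C)O[Li] | intermediate (not isolated)
6 | triisopropoxytitanium enolate of methyl acetate | COC(=C)O[Ti](OC(C)C)(OC(C)C)OC(C)C | intermediate (not isolated)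
7 | methyl (3S)-3-(2-bromo-6-methoxyphenyl)-3-{[(R)-tert-butylsulfinyl]amino}propanoate | CC(C)(C)[S@@](=O)N[C@@H](CC(=O)OC)c1c(Br)cccc1OC | intermediate
8 | methyl (3S)-3-amino-3-(2-bromo-6-methoxyphenyl)propanoate hydrochloride | COC(=O)C[C@H](N)c1c(Br)cccc1OC.Cl | intermediate
9 | methyl 2-[(1S)-7-methoxy-3-oxo-2,3-dihydro-1H-isoindol-1-yl]acetate | COc1cccc2c1[C@H](CC(=O)OC)NC2=O | intermediate
10 | N,N-dimethylacetamide | CC(=O)N(C)C | starting material
11 | 1-bromo-3-methylbut-2-ene (prenyl bromide) | CC(C)=CCBr | starting material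
12 | lithium enolate of N,N-dimethylacetamide | C=C(O[Li])N(C)C | intermediate (not isolated)
13 | N,N,5-trimethylhex-4-enamide | CC(C)=CCCC(=O)N(C)C | intermediate
14 | lithium enolate of N,N,5-trimethylhex-4-enamide | CC(C)=CCC=C(O[Li])N(C)C | intermediate (not isolated)
15 | N,N,5-trimethyl-2-(3-methylbut-2-en-1-yl)hex-4-enamide | CC(C)=CCC(CC=C(C)C)C(=O)N(C)C | intermediate
16 | propyne | CC#C | starting material
17 | N-methyl-N-[5-methyl-2-(3-methylbut-2-en-1-yl)hexa-1,4-dien-1-ylidene]methanaminium triflate (keteniminium salt) | CC(C)=CCC(CC=C(C)C)=C=[N+](C)C.[O-]S(=O)(=O)C(F)(F)F | intermediate (not isolated)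
18 | N-methyl-N-[3-methyl-4,4-bis(3-methylbut-2-en-1-yl)cyclobut-2-en-1-ylidene]methanaminium triflate | C[N+](C)=C1C=C(C)C1(CC=C(C)C)CC=C(C)C.[O-]S(=O)(=O)C(F)(F)F | intermediate (not isolated)
19 | 3-methyl-4,4-bis(3-methylbut-2-en-1-yl)cyclobut-2-en-1-one | O=C1C=C(C)C1(CC=C(C)C)CC=C(C)C | intermediate
20 | dilithio derivative of 9 (N-lithio lactam, lithium ester enolate) | COc1cccc2c1[C@H](C=C(O[Li])OC)N([Li])C2=O | intermediate (not isolated)
21 | dilithium salt of methyl 2-[1-hydroxy-3-methyl-4,4-bis(3-methylbut-2-en-1-yl)cyclobut-2-en-1-yl]-2-[(1S)-7-methoxy-3-oxoisoindolin-1-yl]acetate (alkoxide and N-lithio lactam, mixture at the two new carbons) | COc1cccc2c1[C@H](C(C(=O)OC)C1(O[Li])C=C(C)C1(CC=C(C)C)CC=C(C)C)N([Li])C2=O | intermediate (not isolated)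
22 | dilithium dienolate: N-lithiated methyl (3E)-2-[(1S)-7-methoxy-3-oxoisoindolin-1-yl]-5,9-dimethyl-6-(3-methylbut-2-en-1-yl)-3-(lithiooxy)deca-3,5,8-trienoate | COc1cccc2c1[C@H](C(C(=O)OC)/C(O[Li])=C\C(C)=C(CC=C(C)C)CC=C(C)C)N([Li])C2=O | intermediate (not isolated)
23 | (3R)-3-[2-hydroxy-4-methyl-5,5-bis(3-methylbut-2-en-1-yl)-6-oxocyclohexa-1,3-dien-1-yl]-4-methoxy-2,3-dihydro-1H-isoindol-1-one (CNP0508988.2) | COc1cccc2c1[C@H](C1=C(O)C=C(C)C(CC=C(C)C)(CC=C(C)C)C1=O)NC2=O | target

Total step count: 8. Longest linear sequence: 5 steps (1, 2, 3, 4, 8); steps 5, 6 and 7 build the second fragment.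

Steps most likely to fail

Step 8 (proposed new method). Internal proton transfer from the acidic C-1'–H to the dienolate terminus may outrun acyl transfer and stall the cascade at an open-chain β-keto ester enolate, or the ester enolate may enolise the cyclobutenone instead of adding to it. The fallback is the known benzannulation-type reaction of lithium ynolates with (trialkylsilyl)vinylketenes, which makes the same two bonds by C-acylation and 6π electrocyclization and has no C–H on the nucleophilic carbon. It sets out from sulfinimine 3 and amide 15 and comes back to the route at 23. From 3, chelation-controlled addition of Me3SiC≡CMgBr (CH2Cl2, −78 °C to rt) should give (R)-N-[(1S)-1-(2-bromo-6-methoxyphenyl)-3-(trimethylsilyl)prop-2-yn-1-yl]-2-methylpropane-2-sulfinamide F1, and HCl in MeOH should then give (1S)-1-(2-bromo-6-methoxyphenyl)-3-(trimethylsilyl)prop-2-yn-1-amine hydrochloride F2. Aminocarbonylation as in step 4 should give (3R)-4-methoxy-3-[(trimethylsilyl)ethynyl]-2,3-dihydro-1H-isoindol-1-one F3 (same spatial arrangement as in 9; the descriptor changes only because the silylalkynyl group outranks the aryl carbon), and K2CO3 in MeOH should give (3S)-3-ethynyl-4-methoxy-2,3-dihydro-1H-isoindol-1-one F4. n-BuLi (2 equiv, THF, −78 °C) should give the N,C-dilithio derivative of the ethynyl lactam F5, and oxidation of this acetylide with LiOOtBu should give the dilithio ynolate of the lactam F6. From 15, the keteniminium [2+2] cycloaddition of step 7 run with 1-(triisopropylsilyl)propyne (the iminium carbon bonding to the silicon-bearing alkyne carbon) should give 3-methyl-4,4-bis(3-methylbut-2-en-1-yl)-2-(triisopropylsilyl)cyclobut-2-en-1-one F7, which on heating (toluene, 90 °C) should open to 3,7-dimethyl-4-(3-methylbut-2-en-1-yl)-2-(triisopropylsilyl)octa-1,3,6-trien-1-one F8. Combining F6 and F8 (THF, −78 °C to rt, then AcOH) should give (3R)-3-[2-hydroxy-4-methyl-5,5-bis(3-methylbut-2-en-1-yl)-6-oxo-3-(triisopropylsilyl)cyclohexa-1,3-dien-1-yl]-4-methoxy-2,3-dihydro-1H-isoindol-1-one F9, and protodesilylation of the α-silyl enone (Bu4NF, AcOH, THF) returns to 23.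

Step 7. The keteniminium ion, or acid derived from Tf2O, may be intercepted by the nucleophilic prenyl double bonds (cation–olefin side reactions) faster than it undergoes the intermolecular cycloaddition with a gaseous, weakly nucleophilic alkyne. The fallback is a ketene–alkoxyalkyne [2+2] cycloaddition followed by carbonyl transposition; it sets out from methyl acetate 4 and prenyl bromide 11 and comes back to the route at 19. Alkylation of the lithium enolate of 4 with 11 (LiN(iPr)2, THF, −78 °C, ester added slowly to the base) should give methyl 5-methylhex-4-enoate F10, and a second enolisation and alkylation with 11 should give methyl 5-methyl-2-(3-methylbut-2-en-1-yl)hex-4-enoate F11. LiOH in aqueous THF, then dilute HCl, should give 5-methyl-2-(3-methylbut-2-en-1-yl)hex-4-enoic acid F12, and oxalyl chloride with a trace of DMF should give 5-methyl-2-(3-methylbut-2-en-1-yl)hex-4-enoyl chloride F13. Et3N in the presence of ethoxyacetylene should release 5-methyl-2-(3-methylbut-2-en-1-yl)hexa-1,4-dien-1-one F14, which is trapped in the flask as 3-ethoxy-4,4-bis(3-methylbut-2-en-1-yl)cyclobut-2-en-1-one F15. 1,2-Addition of MeLi should give racemic 3-ethoxy-1-methyl-4,4-bis(3-methylbut-2-en-1-yl)cyclobut-2-en-1-ol F16, and dilute aqueous HCl (ionisation of the allylic alcohol, hydrolysis of the enol ether with loss of ethanol and carbonyl transposition) gives 19.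

Step 2. Facial selectivity may erode at the di-ortho-substituted aldimine through competition between chelated and open transition states, giving a diastereomer mixture that is hard to upgrade. The fallback sets the stereocentre by catalytic asymmetric hydrogenation; it sets out from aldehyde 1 and comes back to the route at 8. SnCl2-catalysed Roskamp homologation of 1 with methyl diazoacetate should give methyl 3-(2-bromo-6-methoxyphenyl)-3-oxopropanoate F17, and NH4OAc in MeOH should give methyl (2Z)-3-amino-3-(2-bromo-6-methoxyphenyl)prop-2-enoate F18. Hydrogenation of the unprotected enamine (Ru(OAc)2 with a SEGPHOS-type atropisomeric diphosphine of the appropriate hand, H2, trifluoroethanol) should give methyl (3S)-3-amino-3-(2-bromo-6-methoxyphenyl)propanoate F19, and HCl in dioxane converts it into 8.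

Further compounds
F1 | step 8 | (R)-N-[(1S)-1-(2-bromo-6-methoxyphenyl)-3-(trimethylsilyl)prop-2-yn-1-yl]-2-methylpropane-2-sulfinamide | CC(C)(C)[S@@](=O)N[C@@H](C#C[Si](C)(C)C)c1c(Br)cccc1OC
F2 | step 8 | (1S)-1-(2-bromo-6-methoxyphenyl)-3-(trimethylsilyl)prop-2-yn-1-amine hydrochloride | C[Si](C)(C)C#C[C@H](N)c1c(Br)cccc1OC.Cl
F3 | step 8 | (3R)-4-methoxy-3-[(trimethylsilyl)ethynyl]-2,3-dihydro-1H-isoindol-1-one | COc1cccc2c1[C@H](C#C[Si](C)(C)C)NC2=O
F4 | step 8 | (3S)-3-ethynyl-4-methoxy-2,3-dihydro-1H-isoindol-1-one | COc1cccc2c1[C@H](C#C)NC2=O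
F5 | step 8 | N,C-dilithio derivative of the ethynyl lactam (N-lithio lactam, lithium acetylide) | COc1cccc2c1[C@H](C#C[Li])N([Li])C2=O
F6 | step 8 | dilithio ynolate of the lactam (N-lithio lactam, lithium ynolate) | COc1cccc2c1[C@H](C#CO[Li])N([Li])C2=O
F7 | step 8 | 3-methyl-4,4-bis(3-methylbut-2-en-1-yl)-2-(triisopropylsilyl)cyclobut-2-en-1-one | O=C1C([Si](C(C)C)(C(C)C)C(C)C)=C(C)C1(CC=C(C)C)CC=C(C)C
F8 | step 8 | 3,7-dimethyl-4-(3-methylbut-2-en-1-yl)-2-(triisopropylsilyl)octa-1,3,6-trien-1-one | O=C=C([Si](C(C)C)(C(C)C)C(C)C)C(C)=C(CC=C(C)C)CC=C(C)C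
F9 | step 8 | (3R)-3-[2-hydroxy-4-methyl-5,5-bis(3-methylbut-2-en-1-yl)-6-oxo-3-(triisopropylsilyl)cyclohexa-1,3-dien-1-yl]-4-methoxy-2,3-dihydro-1H-isoindol-1-one | COc1cccc2c1[C@H](C1=C(O)C([Si](C(C)C)(C(C)C)C(C)C)=C(C)C(CC=C(C)C)(CC=C(C)C)C1=O)NC2=O
F10 | step 7 | methyl 5-methylhex-4-enoate | COC(=O)CCC=C(C)C
F11 | step 7 | methyl 5-methyl-2-(3-methylbut-2-en-1-yl)hex-4-enoate | COC(=O)C(CC=C(C)C)CC=C(C)C
F12 | step 7 | 5-methyl-2-(3-methylbut-2-en-1-yl)hex-4-enoic acid | OC(=O)C(CC=C(C)C)CC=C(C)C
F13 | step 7 | 5-methyl-2-(3-methylbut-2-en-1-yl)hex-4-enoyl chloride | ClC(=O)C(CC=C(C)C)CC=C(C)C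
F14 | step 7 | 5-methyl-2-(3-methylbut-2-en-1-yl)hexa-1,4-dien-1-one (diprenylketene) | O=C=C(CC=C(C)C)CC=C(C)C
F15 | step 7 | 3-ethoxy-4,4-bis(3-methylbut-2-en-1-yl)cyclobut-2-en-1-one | CCOC1=CC(=O)C1(CC=C(C)C)CC=C(C)C
F16 | step 7 | racemic 3-ethoxy-1-methyl-4,4-bis(3-methylbut-2-en-1-yl)cyclobut-2-en-1-ol | CCOC1=CC(C)(O)C1(CC=C(C)C)CC=C(C)C
F17 | step 2 | methyl 3-(2-bromo-6-methoxyphenyl)-3-oxopropanoate | COC(=O)CC(=O)c1c(Br)cccc1OC
F18 | step 2 | methyl (2Z)-3-amino-3-(2-bromo-6-methoxyphenyl)prop-2-enoate | COC(=O)/C=C(\N)c1c(Br)cccc1OC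
F19 | step 2 | methyl (3S)-3-amino-3-(2-bromo-6-methoxyphenyl)propanoate | COC(=O)C[C@H](N)c1c(Br)cccc1OC
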